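## Retrosynthetic overview

1. Structural feature: C2–C3–C4 of ring C, with ring B on C2 and ring A on C4, is a masked trans-1,2-diarylcyclopropane. Trading the O1–C2 bond and one C4–H for a C2–C4 bond folds the flavan into it, and C2 is the only centre that survives.
2. Kazinol E ⇒ (loss of two MOM groups and one pivalate) (2S)-flavan ⇒ ring C reopened to the (S,S)-cyclopropane with a free C8a–OH. O7 stays a pivalate so that ring B, not ring A, gives up the electron.
3. Both prenyl groups (C2', C3') ⇒ aryl bromides, joined by a double Negishi coupling after the cyclopropane is complete. Neither the copper carbene nor the cyclopropyl radical then meets a prenyl alkene.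
4. C4–C4a ⇒ nickel-catalysed decarboxylative arylation of a cyclopropane redox-active ester (5-bromovanillin → dibromostyrene → copper–bis(oxazoline) cyclopropanation) by an arylzinc (4-bromoresorcinol → prenyl ether → aromatic Claisen).
5. Ring order: rings A and B are bought, the three-membered ring is built on ring B, ring A is attached to it, and ring C is closed last at the expense of the three-membered ring.

Key step: step 14

Assumption: the facial preference of the copper–bis(oxazoline) carbene known for styrene is taken to hold for the dibromostyrene of step 4, and in step 12 the less shielded C3'–Br bond is taken to couple first.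

## Route

Step 1
Reactants: 1 5-bromovanillin (3-bromo-4-hydroxy-5-methoxybenzaldehyde)
Product: 2 2,3-dibromo-4-hydroxy-5-methoxybenzaldehyde
Conditions: Br2, Fe powder (cat.), AcOH, 25 to 50 °C
Reagents that add atoms: bromine, BrBr
Why: Electrophilic aromatic bromination: of the two free positions, C6 is para to the methoxy group and open, whereas C2 is wedged between formyl and methoxy, so the second bromine should enter next to the first and complete the contiguous 2,3-dihalo-4,5-dioxygenated pattern that ring B needs.

Step 2
Reactants: 2 2,3-dibromo-4-hydroxy-5-methoxybenzaldehyde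
Product: 3 2,3-dibromo-4,5-dihydroxybenzaldehyde
Conditions: BBr3, CH2Cl2, −78 to 25 °C; then H2O
Reagents that add atoms: none
Why: Lewis-acid cleavage of the aryl methyl ether by BBr3 is routine for brominated vanillins and spares the aldehyde and both C–Br bonds.

Step 3
Reactants: 3 2,3-dibromo-4,5-dihydroxybenzaldehyde
Product: 4 2,3-dibromo-4,5-bis(methoxymethoxy)benzaldehyde
Conditions: MOMCl, iPr2NEt, CH2Cl2, 0 to 25 °C
Reagents that add atoms: chloromethyl methyl ether, COCCl
Why: O-Alkylation of both phenols (MOM acetal protection) gives ethers that withstand ylide, carbenoid, hydroxide, organozinc, fluoride and light, keep ring B electron-rich for step 14 and leave under mild acid at the end.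

Step 4
Reactants: 4 2,3-dibromo-4,5-bis(methoxymethoxy)benzaldehyde
Product: 5 2,3-dibromo-4,5-bis(methoxymethoxy)styrene
Conditions: Ph3PCH3Br, KOtBu, THF, 0 to 25 °C
Reagents that add atoms: methyltriphenylphosphonium bromide, C[P+](c1ccccc1)(c1ccccc1)c1ccccc1.[Br-]
Why: Wittig methylenation of a non-enolisable aldehyde, with the ylide made by an alkoxide base so that no alkyllithium can exchange the aryl bromides.

Step 5
Reactants: 5 2,3-dibromo-4,5-bis(methoxymethoxy)styrene; 6 ethyl diazoacetate
Product: 7 ethyl (1S,2S)-2-[2,3-dibromo-4,5-bis(methoxymethoxy)phenyl]cyclopropane-1-carboxylate (trans)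
Conditions: Cu(O3SCF3)·0.5C6H6 (2 mol %), 2,2'-(propane-2,2-diyl)bis[(4R)-4-tert-butyl-4,5-dihydrooxazole] (2.2 mol %), CH2Cl2, 25 °C, slow addition of 6; chromatography
Reagents that add atoms: ethyl diazoacetate 6, CCOC(=O)C=[N+]=[N-]
Why: Copper–bis(oxazoline) asymmetric cyclopropanation: the vinyl group is the only alkene present (prenyl groups, which would compete for the electrophilic carbene, are still missing), the C2-symmetric (R,R)-ligand directs the carbene to the face that gives the trans-(1S,2S) ester and so fixes (S) at the aryl-bearing carbon, the future C2, and the minor cis ester, which carries the opposite configuration at that carbon, is removed by chromatography at this stage.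

Step 6
Reactants: 7 ethyl (1S,2S)-2-[2,3-dibromo-4,5-bis(methoxymethoxy)phenyl]cyclopropane-1-carboxylate
Product: 8 (1S,2S)-2-[2,3-dibromo-4,5-bis(methoxymethoxy)phenyl]cyclopropane-1-carboxylic acid
Conditions: LiOH·H2O, THF/MeOH/H2O, 40 °C; then cold 1 M HCl to pH 4
Reagents that add atoms: lithium hydroxide, [Li+].[OH-]
Why: Saponification of the ethyl ester needs no acid stronger than a cold, brief work-up, so the MOM ethers survive (the reason for choosing the ethyl rather than a tert-butyl ester), and epimerisation next to the carboxylate would be harmless because that centre is remade in step 11.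

Step 7
Reactants: 8 (1S,2S)-2-[2,3-dibromo-4,5-bis(methoxymethoxy)phenyl]cyclopropane-1-carboxylic acid
Product: 9 1,3-dioxoisoindolin-2-yl (1S,2S)-2-[2,3-dibromo-4,5-bis(methoxymethoxy)phenyl]cyclopropane-1-carboxylate
Conditions: N-hydroxyphthalimide, iPrN=C=NiPr, DMAP (cat.), CH2Cl2, 25 °C
Reagents that add atoms: N-hydroxyphthalimide, O=C1c2ccccc2C(=O)N1O
Why: Carbodiimide (Steglich-type) esterification with N-hydroxyphthalimide gives the redox-active ester under neutral conditions without touching either stereocentre.

Step 8
Reactants: 10 4-bromoresorcinol; 11 prenyl bromide (1-bromo-3-methylbut-2-ene)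
Product: 12 2-bromo-5-(3-methylbut-2-enyloxy)phenol
Conditions: K2CO3 (1 equiv), 11 (1 equiv), acetone, 25 to 50 °C
Reagents that add atoms: prenyl bromide 11, CC(C)=CCBr
Why: Williamson ether synthesis with one equivalent of halide: the hydroxyl para to bromine is unhindered and gives the more nucleophilic phenoxide, whereas the one ortho to bromine is shielded and its anion stabilised, so mono-alkylation should favour the oxygen that becomes O7, with the isomer and the bis-ether removed by chromatography.

Step 9
Reactants: 12 2-bromo-5-(3-methylbut-2-enyloxy)phenol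
Product: 13 [2-bromo-5-(3-methylbut-2-enyloxy)phenoxy](tert-butyl)dimethylsilane
Conditions: TBSCl, imidazole, DMF, 25 °C
Reagents that add atoms: tert-butyldimethylsilyl chloride, CC(C)(C)[Si](C)(C)Cl
Why: Silylation of the remaining phenol (the future O1) gives an ether that stands heat and organozinc chemistry and can later be removed by fluoride in the presence of MOM and pivalate groups.

Step 10
Reactants: 13 [2-bromo-5-(3-methylbut-2-enyloxy)phenoxy](tert-butyl)dimethylsilane
Product: 15 4-bromo-5-(tert-butyldimethylsilyloxy)-2-(2-methylbut-3-en-2-yl)phenyl pivalate, via free phenol 14 (not isolated)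
Conditions: pivalic anhydride, N,N-diethylaniline, 190 °C, sealed tube, argon
Reagents that add atoms: pivalic anhydride, CC(C)(C)C(=O)OC(=O)C(C)(C)C
Why: Aromatic Claisen rearrangement: the [3,3] shift inverts the prenyl unit into the 1,1-dimethylallyl group at the free ortho position away from the bulky silyl ether, bromine blocks the para position against a following Cope shift, and in situ acylation of the liberated phenol stops cyclisation onto the new alkene and installs the electron-withdrawing O7 group wanted in step 14.

Step 11
Reactants: 9 1,3-dioxoisoindolin-2-yl (1S,2S)-2-[2,3-dibromo-4,5-bis(methoxymethoxy)phenyl]cyclopropane-1-carboxylate; 15 4-bromo-5-(tert-butyldimethylsilyloxy)-2-(2-methylbut-3-en-2-yl)phenyl pivalate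
Product: 17 4-{(1S,2S)-2-[2,3-dibromo-4,5-bis(methoxymethoxy)phenyl]cyclopropyl}-5-(tert-butyldimethylsilyloxy)-2-(2-methylbut-3-en-2-yl)phenyl pivalate (trans), via arylzinc chloride 16 (not isolated)
Conditions: 15 (3 equiv), Mg turnings, LiCl, ZnCl2, THF, 25 °C; then 9, NiCl2·MeOCH2CH2OMe (20 mol %), 4,4'-di-tert-butyl-2,2'-bipyridine (40 mol %), THF/DMF, 25 °C; chromatography
Reagents that add atoms: none
Why: Nickel-catalysed decarboxylative Negishi-type arylation of a redox-active ester: magnesium insertion with ZnCl2 present traps the aryl anion as the zinc reagent before it can attack the pivalate or trigger O-to-C silyl migration, single-electron reduction of 9 releases CO2 and a rapidly inverting cyclopropyl radical that does not ring-open, and the aryl–nickel species captures it on the face away from ring B, so that C4 is set trans by substrate control while C2 stays untouched, the doubly ortho-flanked C–Br bonds being expected to resist the bipyridine–nickel catalyst at room temperature and no ortho-prenyl alkene yet being there to trap the radical in a 6-exo cyclisation.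

Step 12
Reactants: 17 trans-(S,S)-diarylcyclopropane dibromide; 11 prenyl bromide
Product: 19 4-{(1S,2S)-2-[4,5-bis(methoxymethoxy)-2,3-bis(3-methylbut-2-enyl)phenyl]cyclopropyl}-5-(tert-butyldimethylsilyloxy)-2-(2-methylbut-3-en-2-yl)phenyl pivalate, via monoprenylated bromide 18 (not isolated)
Conditions: prenylzinc bromide (from 11, Zn dust, LiCl, THF, 0 °C; 3 equiv), Pd(OAc)2 (5 mol %), CPhos (10 mol %), THF, 25 to 50 °C
Reagents that add atoms: prenylzinc bromide, CC(C)=CC[Zn]Br, made from prenyl bromide 11, CC(C)=CCBr
Why: Linear-selective Negishi prenylation: oxidative addition of zerovalent palladium bearing a bulky biarylphosphine into each hindered C–Br bond, transmetalation and reductive elimination from the less substituted allyl terminus should give the normal prenyl groups at C3' and C2', and the base-free conditions spare silyl ether, pivalate and cyclopropane.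

Step 13
Reactants: 19 diprenylated silyl ether
Product: 20 4-{(1S,2S)-2-[4,5-bis(methoxymethoxy)-2,3-bis(3-methylbut-2-enyl)phenyl]cyclopropyl}-5-hydroxy-2-(2-methylbut-3-en-2-yl)phenyl pivalate (key-step precursor)
Conditions: Bu4NF, AcOH (1:1), THF, 0 °C
Reagents that add atoms: none
Why: Fluoride-induced desilylation of the aryl silyl ether, buffered by acetic acid so that no free phenoxide can shuffle the pivalate, leaves MOM ethers, alkenes and the cyclopropane alone.

Step 14
Reactants: 20 trans-(S,S)-cyclopropyl phenol
Product: 21 (2S)-2-[4,5-bis(methoxymethoxy)-2,3-bis(3-methylbut-2-enyl)phenyl]-6-(2-methylbut-3-en-2-yl)chroman-7-yl pivalate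
Conditions: 9-mesityl-10-methylacridinium tetrafluoroborate (5 mol %), 2,4,6-triisopropylbenzenethiol (20 mol %), ClCH2CH2Cl, 450 nm LEDs, 0 °C, argon
Reagents that add atoms: none
Why: Proposed new method: the excited acridinium should take one electron from ring B of 20, a trialkylated catechol diether that is easier to oxidise than the O7-pivaloylated ring A and far easier than any of the three alkenes, which turns the C2–C4 bond, the only ring bond flanked by both arenes, into a long one-electron bond with positive charge building at C2 para to the C4' oxygen; the C8a hydroxyl adds to C2, its proton passes to thiolate, the C4 benzylic radical takes a hydrogen atom from the arenethiol, and the thiyl radical re-oxidises the acridinyl radical, so the step is a redox-neutral isomerisation. The closest known reaction type is the photoredox ring-opening hydrofunctionalisation of arylcyclopropanes by external alcohols, carboxylates and azoles, a three-electron nucleophilic substitution on the radical cation that inverts the attacked carbon, whereas a phenol tethered to the departing carbon and a chroman as product have not been shown. Ring C closes in a 6-endo-tet mode through a half-chair in which C3 remains the bridge and both C2 and the departing C4 become ring members. Since O1 is tied to C4 through C4a and C8a it meets C2 roughly at right angles to the breaking bond and not collinear with it, so the substitution must be coupled to a turn of the C2 terminus about C2–C3: in the trans isomer O1 lies on the face opposite ring B, the sterically open turn swings the ortho-prenylated ring B outward into the pseudo-equatorial position and brings the rear lobe of C2 up to O1, and the bond forms on the side away from C4, that is with inversion, so the (S) centre set in step 5 becomes (2S) of 21 (same letter because O1 outranks ring B while C4 did not) and the C4 centre is erased. The step needs attack at C2 rather than C3, which the doubly benzylic C2–C4 bond secures, closure faster than free rotation in an open benzylic cation, which the non-polar solvent, the low temperature, the absence of acid and the attenuated ring A are meant to secure, and inert alkenes, which hole localisation on ring B and a hindered thiol used only in catalytic amount are meant to secure.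

Step 15
Reactants: 21 (2S)-flavan 7-pivalate
Product: 22 (2S)-2-[4,5-bis(methoxymethoxy)-2,3-bis(3-methylbut-2-enyl)phenyl]-6-(2-methylbut-3-en-2-yl)chroman-7-ol
Conditions: K2CO3, MeOH/THF, 50 °C
Reagents that add atoms: none
Why: Base-catalysed methanolysis (transesterification) of the aryl ester is safe for the C2 stereocentre because ring B is still fully etherified and cannot form a quinone methide.

Step 16
Reactants: 22 (2S)-flavan-7-ol bis(methoxymethyl) ether
Product: 23 kazinol E
Conditions: HCl (1 M in MeOH), MeOH/THF, 25 to 35 °C
Reagents that add atoms: none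
Why: Acid-catalysed acetal exchange with methanol removes both aryl MOM ethers under the dilute, near-ambient conditions customary for prenylated phenols, which are too mild to protonate the alkenes or to ionise the C2–O1 bond, so the (2S) centre is kept.

## Compound list

1 | 5-bromovanillin | COc1cc(C=O)cc(Br)c1O | starting material
2 | 2,3-dibromo-4-hydroxy-5-methoxybenzaldehyde | COc1cc(C=O)c(Br)c(Br)c1O | intermediate
3 | 2,3-dibromo-4,5-dihydroxybenzaldehyde | O=Cc1cc(O)c(O)c(Br)c1Br | intermediate
4 | 2,3-dibromo-4,5-bis(methoxymethoxy)benzaldehyde | COCOc1cc(C=O)c(Br)c(Br)c1OCOC | intermediate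
5 | 2,3-dibromo-4,5-bis(methoxymethoxy)styrene | C=Cc1cc(OCOC)c(OCOC)c(Br)c1Br | intermediate
6 | ethyl diazoacetate | CCOC(=O)C=[N+]=[N-] | starting material
7 | ethyl (1S,2S)-2-[2,3-dibromo-4,5-bis(methoxymethoxy)phenyl]cyclopropane-1-carboxylate | CCOC(=O)[C@H]1C[C@@H]1c2cc(OCOC)c(OCOC)c(Br)c2Br | intermediate
8 | (1S,2S)-2-[2,3-dibromo-4,5-bis(methoxymethoxy)phenyl]cyclopropane-1-carboxylic acid | OC(=O)[C@H]1C[C@@H]1c2cc(OCOC)c(OCOC)c(Br)c2Br | intermediate
9 | N-acyloxyphthalimide (redox-active ester) of 8 | O=C(ON1C(=O)c2ccccc2C1=O)[C@H]3C[C@@H]3c4cc(OCOC)c(OCOC)c(Br)c4Br | intermediate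
10 | 4-bromoresorcinol | Oc1ccc(Br)c(O)c1 | starting material
11 | prenyl bromide | CC(C)=CCBr | starting material
12 | 2-bromo-5-(3-methylbut-2-enyloxy)phenol | CC(C)=CCOc1ccc(Br)c(O)c1 | intermediate
13 | [2-bromo-5-(3-methylbut-2-enyloxy)phenoxy](tert-butyl)dimethylsilane | CC(C)=CCOc1ccc(Br)c(O[Si](C)(C)C(C)(C)C)c1 | intermediate
14 | 4-bromo-5-(tert-butyldimethylsilyloxy)-2-(2-methylbut-3-en-2-yl)phenol (not isolated) | C=CC(C)(C)c1cc(Br)c(O[Si](C)(C)C(C)(C)C)cc1O | intermediate
15 | 4-bromo-5-(tert-butyldimethylsilyloxy)-2-(2-methylbut-3-en-2-yl)phenyl pivalate | C=CC(C)(C)c1cc(Br)c(O[Si](C)(C)C(C)(C)C)cc1OC(=O)C(C)(C)C | intermediate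
16 | arylzinc chloride from 15 (not isolated) | C=CC(C)(C)c1cc([Zn]Cl)c(O[Si](C)(C)C(C)(C)C)cc1OC(=O)C(C)(C)C | intermediate
17 | trans-(1S,2S)-diarylcyclopropane, ring B 2,3-dibromide, O1 silyl ether, O7 pivalate | C=CC(C)(C)c1cc([C@H]2C[C@@H]2c3cc(OCOC)c(OCOC)c(Br)c3Br)c(O[Si](C)(C)C(C)(C)C)cc1OC(=O)C(C)(C)C | intermediate
18 | monoprenylated bromide, C3' coupled, C2'–Br left (not isolated) | C=CC(C)(C)c1cc([C@H]2C[C@@H]2c3cc(OCOC)c(OCOC)c(CC=C(C)C)c3Br)c(O[Si](C)(C)C(C)(C)C)cc1OC(=O)C(C)(C)C | intermediate
19 | trans-(1S,2S)-diarylcyclopropane, ring B 2,3-diprenyl, O1 silyl ether, O7 pivalate | C=CC(C)(C)c1cc([C@H]2C[C@@H]2c3cc(OCOC)c(OCOC)c(CC=C(C)C)c3CC=C(C)C)c(O[Si](C)(C)C(C)(C)C)cc1OC(=O)C(C)(C)C | intermediate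
20 | key-step precursor: trans-(1S,2S)-diarylcyclopropane with free C8a–OH, O7 pivalate | C=CC(C)(C)c1cc([C@H]2C[C@@H]2c3cc(OCOC)c(OCOC)c(CC=C(C)C)c3CC=C(C)C)c(O)cc1OC(=O)C(C)(C)C | intermediate
21 | key-step product: (2S)-flavan, ring B bis(MOM) ether, O7 pivalate | C=CC(C)(C)c1cc2c(cc1OC(=O)C(C)(C)C)O[C@H](c3cc(OCOC)c(OCOC)c(CC=C(C)C)c3CC=C(C)C)CC2 | intermediate
22 | (2S)-flavan-7-ol, ring B bis(MOM) ether | C=CC(C)(C)c1cc2c(cc1O)O[C@H](c3cc(OCOC)c(OCOC)c(CC=C(C)C)c3CC=C(C)C)CC2 | intermediate
23 | kazinol E | C=CC(C)(C)c1cc2c(cc1O)O[C@H](c1cc(O)c(O)c(CC=C(C)C)c1CC=C(C)C)CC2 | target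

## Step count and risks

Total steps: 16. Longest linear sequence: 13 (steps 1–7 and 11–16, from 5-bromovanillin).

**1. Step 14 (Proposed new method).**
- What may go wrong:
  - Loss of stereochemical memory by rotation about C2–C3 and C3–C4 in a fully opened radical cation before O1–C2 bonding.
  - Reversible opening followed by back electron transfer, which would racemise or isomerise the cyclopropane.
  - Closure with ring B turning inward, which is the retentive sense.
  - Thiyl addition to the vinyl group, or hydrogen abstraction from the benzylic-allylic CH2 groups.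
  - Renewed oxidation of the product at ring B with exchange of the C2–H.
- If the closure proved stereospecific but retentive, the (S,S)-ligand in step 5 would correct it.
- The fallback gives up the cyclopropane and closes O1–C2 by a classical SN2 reaction. It sets out from aldehyde 4 and bromide 15 and comes back at 21. Stille coupling of 4 with tributyl(3-methylbut-2-enyl)stannane (Pd(PPh3)4, DMF, 100 °C) should give 4,5-bis(methoxymethoxy)-2,3-bis(3-methylbut-2-enyl)benzaldehyde F1. Vinylmagnesium bromide should add to it to give the racemic aryl vinyl carbinol F2. Heck arylation of F2 with 15 (Pd(OAc)2, P(o-tolyl)3, Et3N, DMF, 90 °C) should give the 1,3-diarylpropan-1-one F3, because β-hydride elimination towards the carbinol carbon and tautomerisation lead to the saturated ketone. Noyori asymmetric transfer hydrogenation (RuCl(p-cymene)[(R,R)-TsDPEN], HCO2H/Et3N) leaves isolated alkenes alone and should give the (R)-carbinol F4. Buffered Bu4NF should free the phenol to give the hydroxy phenol F5. Mitsunobu etherification (PPh3, DIAD, THF, 0 °C) should then close ring C with inversion to 21.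

**2. Step 11.**
- What may go wrong:
  - Slow capture of the cyclopropyl radical by the ortho-silyloxy aryl–nickel species, so that reduction or dimerisation of the radical takes over.
  - Insertion of low-valent nickel into the C–Br bonds.
  - Incomplete trans selectivity.
- The fallback replaces radical capture at nickel by a stereoretentive two-electron coupling. It sets out from 9 and 16 and comes back at 17. Photochemical decarboxylative borylation of 9 (B2cat2, DMAc, blue LEDs; then pinacol, Et3N) should give the trans-cyclopropylboronic acid pinacol ester F6. Quenching arylzinc 16 with iodine should give the aryl iodide F7. Suzuki–Miyaura coupling of F6 with F7 (Pd(OAc)2, SPhos, K3PO4, toluene/H2O, 80 °C) should give 17, because palladium enters the C–I bond well before the doubly flanked C–Br bonds.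

**3. Step 12.**
- What may go wrong:
  - Stalling after the first coupling, because the second C–Br bond is shielded on both sides.
  - Transfer of the prenyl unit through its tertiary terminus.
  - Protodebromination.
- The fallback changes from catalytic cross-coupling to a stoichiometric π-allylnickel halide coupling. It sets out from 17, passes through 18 and comes back at 19, and makes no new compound (F0). The η3-prenylnickel bromide dimer [(C5H9)NiBr]2, made from 11 and Ni(cod)2, would be heated with 17 in DMF at 50 °C. This is a known way to prenylate doubly ortho-substituted aryl bromides at the primary allyl terminus, and it tolerates esters.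

## Further compounds

F1 | step 14 | 4,5-bis(methoxymethoxy)-2,3-bis(3-methylbut-2-enyl)benzaldehyde | COCOc1cc(C=O)c(CC=C(C)C)c(CC=C(C)C)c1OCOC
F2 | step 14 | racemic 1-[4,5-bis(methoxymethoxy)-2,3-bis(3-methylbut-2-enyl)phenyl]prop-2-en-1-ol | C=CC(O)c1cc(OCOC)c(OCOC)c(CC=C(C)C)c1CC=C(C)C
F3 | step 14 | 1-(ring B aryl)-3-(ring A aryl)propan-1-one, O1 silyl ether, O7 pivalate | C=CC(C)(C)c1cc(CCC(=O)c2cc(OCOC)c(OCOC)c(CC=C(C)C)c2CC=C(C)C)c(O[Si](C)(C)C(C)(C)C)cc1OC(=O)C(C)(C)C
F4 | step 14 | (R)-1-(ring B aryl)-3-(ring A aryl)propan-1-ol, O1 silyl ether, O7 pivalate | C=CC(C)(C)c1cc(CC[C@@H](O)c2cc(OCOC)c(OCOC)c(CC=C(C)C)c2CC=C(C)C)c(O[Si](C)(C)C(C)(C)C)cc1OC(=O)C(C)(C)C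
F5 | step 14 | (R)-1-(ring B aryl)-3-(ring A aryl)propan-1-ol with free C8a–OH, O7 pivalate | C=CC(C)(C)c1cc(CC[C@@H](O)c2cc(OCOC)c(OCOC)c(CC=C(C)C)c2CC=C(C)C)c(O)cc1OC(=O)C(C)(C)C
F6 | step 11 | 2-{(1S,2S)-2-[2,3-dibromo-4,5-bis(methoxymethoxy)phenyl]cyclopropyl}-4,4,5,5-tetramethyl-1,3,2-dioxaborolane (trans) | CC1(C)OB(OC1(C)C)[C@H]2C[C@@H]2c3cc(OCOC)c(OCOC)c(Br)c3Br
F7 | step 11 | 5-(tert-butyldimethylsilyloxy)-4-iodo-2-(2-methylbut-3-en-2-yl)phenyl pivalate | C=CC(C)(C)c1cc(I)c(O[Si](C)(C)C(C)(C)C)cc1OC(=O)C(C)(C)C
F0 | step 12 | none | none
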